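**Retrosynthetic overview**

1. Target 29 comes from tribenzyl dialdehyde 28 by hydrogenolysis, and 28 from 26 by unmasking the ring A CH2OSi group (future C3 aldehyde) and the ring B acetal.
2. Key disconnection: ring A (C1 acyl carbon, C2–OH, C3–CHO, C4–OMe, C5–H, C6–CH3) is a 3-alkoxyphenol with a carbon substituent between OH and OMe, and its C5–C6(CH3)–C1 unit with the ester carbon is a 3-methylbut-2-enoate. It is therefore built by vinylketene–ynol ether benzannulation from diazoketone 17 and alkyne 21, forming C2–C3, C4–C5 and C1–C2.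
3. 17 comes from methyl ketone 15 by diazo transfer, and 15 from ring B phenol 10 and the (E)-keto acid 13, so the depside ester bond is made from an unhindered acid chloride before ring A exists.
4. Ring B is not constructed: orsellinic acid is formylated at C3, iodinated at C5, protected, and the iodide turned into the phenol. Alkyne 21 comes from chloroacetaldehyde dimethyl acetal, formaldehyde and TBSCl.
5. Ring order: ring B (purchased aromatic) first, ring A last, in step 13.

Key step: step 13

Remark: the target has no stereocentre; the only stereochemical element in the route is the E geometry of the side-chain alkene (12 to 17), and crude materials carried forward without purification are treated as not isolated.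

**Route**

Step 1
Reactants: 1 orsellinic acid
Product: 2 benzyl 2,4-dihydroxy-6-methylbenzoate
Conditions: BnBr, KHCO3, DMF, rt
Reagents that add atoms: benzyl bromide, BrCc1ccccc1
Why: Carboxylate O-alkylation (SN2) with bicarbonate as base leaves both phenols, which are far less acidic, untouched and installs the ester that is removed by hydrogenolysis at the end.

Step 2
Reactants: 2 benzyl 2,4-dihydroxy-6-methylbenzoate
Product: 4 benzyl 3-formyl-2,4-dihydroxy-6-methylbenzoate, via chloro ether 3 (not isolated)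
Conditions: Cl2CHOMe, TiCl4, CH2Cl2, −20 to 0 °C; then ice-cold 1 M HCl
Reagents that add atoms: dichloromethyl methyl ether, COC(Cl)Cl; water, O
Why: Rieche formylation, in which titanium bound to the two phenolic oxygens and the ester carbonyl should direct the electrophile to C3 between the hydroxyls, and hydrolysis of the chloro ether on work-up gives the doubly hydrogen-bonded aldehyde.

Step 3
Reactants: 4 benzyl 3-formyl-2,4-dihydroxy-6-methylbenzoate
Product: 5 benzyl 3-formyl-2,4-dihydroxy-5-iodo-6-methylbenzoate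
Conditions: N-iodosuccinimide, CF3CO2H (cat.), MeCN, 0 °C to rt
Reagents that add atoms: N-iodosuccinimide, O=C1CCC(=O)N1I
Why: Electrophilic aromatic iodination can only take place at C5, the single unsubstituted ring carbon, which is ortho to the 4-OH and para to the 2-OH.

Step 4
Reactants: 5 benzyl 3-formyl-2,4-dihydroxy-5-iodo-6-methylbenzoate
Product: 6 benzyl 2,4-bis(benzyloxy)-3-formyl-5-iodo-6-methylbenzoate
Conditions: BnBr, K2CO3, Bu4NI (cat.), DMF, 60 °C
Reagents that add atoms: benzyl bromide, BrCc1ccccc1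
Why: Williamson etherification under forcing carbonate conditions alkylates both chelated phenols and gives ethers that tolerate organomagnesium, amide base, ketene and fluoride chemistry and leave together with the ester at the end.

Step 5
Reactants: 6 benzyl 2,4-bis(benzyloxy)-3-formyl-5-iodo-6-methylbenzoate
Product: 7 benzyl 2,4-bis(benzyloxy)-3-(1,3-dioxolan-2-yl)-5-iodo-6-methylbenzoate
Conditions: HOCH2CH2OH, TsOH·H2O (cat.), toluene, reflux, Dean–Stark; Et3N quench
Reagents that add atoms: ethylene glycol, OCCO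
Why: Acid-catalysed acetalisation with azeotropic removal of water masks the one carbonyl group that an aryl Grignard reagent, a lithium enolate or excited-state chemistry would attack, the benzyl ester being shielded by two ortho substituents.

Step 6
Reactants: 7 benzyl 2,4-bis(benzyloxy)-3-(1,3-dioxolan-2-yl)-5-iodo-6-methylbenzoate
Product: 10 benzyl 2,4-bis(benzyloxy)-3-(1,3-dioxolan-2-yl)-5-hydroxy-6-methylbenzoate, via arylmagnesium chloride 8 (not isolated), via dimethyl arylboronate 9 (not isolated)
Conditions: iPrMgCl·LiCl, THF, 0 °C to rt; B(OMe)3, 0 °C to rt; then 30% H2O2, aq NaHCO3, 0 °C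
Reagents that add atoms: hydrogen peroxide, OO
Why: Iodine–magnesium exchange (helped by the ortho benzyloxy group and tolerated by the shielded ester), trapping as the boronate and oxidative 1,2-migration of aryl from boron to oxygen turn the C5–iodine bond into the one free phenol of ring B.

Step 7
Reactants: 11 butane-2,3-dione
Product: 12 tert-butyl (2E)-3-methyl-4-oxopent-2-enoate
Conditions: Ph3P=CHCO2tBu, CH2Cl2, rt
Reagents that add atoms: tert-butyl (triphenylphosphoranylidene)acetate, CC(C)(C)OC(=O)C=P(c1ccccc1)(c1ccccc1)c1ccccc1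
Why: Wittig olefination of one carbonyl of the symmetrical diketone with a stabilised ylide should give the E trisubstituted enoate, with the acetyl group trans to the ester, as usual for stabilised ylides.

Step 8
Reactants: 12 tert-butyl (2E)-3-methyl-4-oxopent-2-enoate
Product: 13 (2E)-3-methyl-4-oxopent-2-enoic acid
Conditions: CF3CO2H, CH2Cl2, 0 °C to rt
Reagents that add atoms: none
Why: Acidolysis of the tert-butyl ester with loss of isobutene frees the acid without touching the enone, and the E geometry keeps the acid from closing onto the ketone as a hydroxybutenolide.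

Step 9
Reactants: 13 (2E)-3-methyl-4-oxopent-2-enoic acid and 10 benzyl 2,4-bis(benzyloxy)-3-(1,3-dioxolan-2-yl)-5-hydroxy-6-methylbenzoate
Product: 15 benzyl 2,4-bis(benzyloxy)-3-(1,3-dioxolan-2-yl)-6-methyl-5-{[(2E)-3-methyl-4-oxopent-2-enoyl]oxy}benzoate, via acid chloride 14 (not isolated)
Conditions: (COCl)2, DMF (cat.), CH2Cl2, 0 °C to rt, evaporate; then 10, pyridine, DMAP (cat.), CH2Cl2, 0 °C to rt
Reagents that add atoms: none
Why: Acylation of the di-ortho-substituted phenol by a small unhindered acid chloride under nucleophilic catalysis forms the future depside ester bond before ring A exists, and pyridine is used in place of a trialkylamine so that the enoyl chloride is not dehydrochlorinated to a vinylketene and deconjugated.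

Step 10
Reactants: 15 benzyl 2,4-bis(benzyloxy)-3-(1,3-dioxolan-2-yl)-6-methyl-5-{[(2E)-3-methyl-4-oxopent-2-enoyl]oxy}benzoate
Product: 17 benzyl 2,4-bis(benzyloxy)-5-{[(2E)-5-diazo-3-methyl-4-oxopent-2-enoyl]oxy}-3-(1,3-dioxolan-2-yl)-6-methylbenzoate, via trifluoroacetyl diketone 16 (not isolated)
Conditions: LiN(SiMe3)2, THF, −78 °C (15 added to the base); CF3CO2CH2CF3, −78 °C; aq NH4Cl; then MsN3, Et3N, H2O (1 equiv), MeCN, rt
Reagents that add atoms: methanesulfonyl azide, CS(=O)(=O)N=[N+]=[N-]
Why: Detrifluoroacetylative diazo transfer (kinetic enolisation of the methyl ketone, which is more acidic than the vinylogous C3 methyl group, C-trifluoroacetylation, then transfer of N2 from the sulfonyl azide with loss of the trifluoroacetyl group) should give the unsaturated diazoketone without exposing the 4-oxo-enoate double bond to diazomethane, which would add to it as a 1,3-dipole if an acid chloride were used instead.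

Step 11
Reactants: 18 chloroacetaldehyde dimethyl acetal
Product: 20 3-methoxyprop-2-yn-1-ol, via lithium methoxyacetylide 19 (not isolated)
Conditions: LiNEt2 (3.1 equiv, from n-BuLi and Et2NH), THF, 0 °C; (CH2O)n, −78 °C to rt; aq NH4Cl
Reagents that add atoms: formaldehyde (as paraformaldehyde), C=O
Why: Twofold base-induced elimination (HCl, then MeOH) and deprotonation give lithium methoxyacetylide, which adds to formaldehyde as an ordinary acetylide 1,2-addition.

Step 12
Reactants: 20 3-methoxyprop-2-yn-1-ol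
Product: 21 tert-butyl[(3-methoxyprop-2-yn-1-yl)oxy]dimethylsilane
Conditions: TBSCl, imidazole, CH2Cl2, 0 °C to rt (crude 20 used at once)
Reagents that add atoms: tert-butyldimethylsilyl chloride, CC(C)(C)[Si](C)(C)Cl
Why: Standard silylation of the primary alcohol removes the hydroxyl that would trap the ketene and stabilises the acid-sensitive alkoxypropargyl alcohol.

Step 13
Reactants: 17 benzyl 2,4-bis(benzyloxy)-5-{[(2E)-5-diazo-3-methyl-4-oxopent-2-enoyl]oxy}-3-(1,3-dioxolan-2-yl)-6-methylbenzoate and 21 tert-butyl[(3-methoxyprop-2-yn-1-yl)oxy]dimethylsilane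
Product: 26 benzyl 2,4-bis(benzyloxy)-5-{[3-({[tert-butyl(dimethyl)silyl]oxy}methyl)-2-hydroxy-4-methoxy-6-methylbenzoyl]oxy}-3-(1,3-dioxolan-2-yl)-6-methylbenzoate, via vinylketene 22 (not isolated), via vinylcyclobutenone 23 (not isolated), via dienylketene 24 (not isolated), via cyclohexadienone 25 (not isolated)
Conditions: hν (medium-pressure Hg lamp, Pyrex filter, above 300 nm), 21 (2.5 equiv), degassed ClCH2CH2Cl (0.03 M), rt; then 80 °C
Reagents that add atoms: none
Why: Irradiation expels N2 and the alkenyl group migrates (photochemical Wolff rearrangement) to give vinylketene 22 with its E alkene intact, which adds [2+2] to the ynol ether to give 23; four-electron electrocyclic opening gives dienylketene 24, and thermal six-electron disrotatory electrocyclisation (6-endo closure of ring A through the new C1–C2 bond) followed by enolisation of 25 gives the phenol. This is the Danheiser benzannulation in its diazoketone variant, known for unsaturated diazoketones with alkoxy- and siloxyalkynes. The bonds C2–C3 and C4–C5 come from the cycloaddition and C1–C2 from the electrocyclisation, so the ketene oxygen becomes the C2 hydroxyl, the methoxy-bearing alkyne carbon becomes C4 and the CH2OSi-bearing carbon becomes C3. No stereocentre is formed, the sp3 centres of 23 and 25 being transient. The step needs the regiochemistry of the cycloaddition, secured by the polarised ynol ether whose nucleophilic carbon (the one remote from oxygen) bonds to the ketene carbonyl carbon, and it needs the ester to stay trans to the ketene, secured by the E alkene, which rules out oxa-electrocyclisation to a 2-pyranone. Light above 300 nm should excite the diazoketone but not the aryl ester or benzyl groups, the methyl ynol ether has no retro-ene path at 80 °C, and the product phenol is hydrogen-bonded to the ester and flanked by CH2OSi, so it should not intercept the ketene.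

Step 14
Reactants: 26 benzyl 2,4-bis(benzyloxy)-5-{[3-({[tert-butyl(dimethyl)silyl]oxy}methyl)-2-hydroxy-4-methoxy-6-methylbenzoyl]oxy}-3-(1,3-dioxolan-2-yl)-6-methylbenzoate
Product: 27 benzyl 2,4-bis(benzyloxy)-3-formyl-5-{[2-hydroxy-3-(hydroxymethyl)-4-methoxy-6-methylbenzoyl]oxy}-6-methylbenzoate
Conditions: 48% aq HF, MeCN, 0 °C to rt
Reagents that add atoms: water, O
Why: Fluoride-assisted cleavage of the primary silyl ether and acid-catalysed hydrolysis of the very labile 2,6-dialkoxyaryl dioxolane run together in a weakly acidic aqueous medium that leaves the benzyl groups and both aryl esters intact.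

Step 15
Reactants: 27 benzyl 2,4-bis(benzyloxy)-3-formyl-5-{[2-hydroxy-3-(hydroxymethyl)-4-methoxy-6-methylbenzoyl]oxy}-6-methylbenzoate
Product: 28 benzyl 2,4-bis(benzyloxy)-3-formyl-5-[(3-formyl-2-hydroxy-4-methoxy-6-methylbenzoyl)oxy]-6-methylbenzoate
Conditions: activated MnO2, CH2Cl2, rt
Reagents that add atoms: none
Why: MnO2 oxidation of the benzylic (salicyl) alcohol stops at the aldehyde, which is hydrogen-bonded to the C2 hydroxyl, and touches no other group.

Step 16
Reactants: 28 benzyl 2,4-bis(benzyloxy)-3-formyl-5-[(3-formyl-2-hydroxy-4-methoxy-6-methylbenzoyl)oxy]-6-methylbenzoate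
Product: 29 target
Conditions: H2 (1 atm), 10% Pd/C, EtOAc, rt, stopped at full debenzylation
Reagents that add atoms: none
Why: Catalytic hydrogenolysis should cleave the benzyl ester and the two aryl benzyl ethers (all next to carbonyl groups) faster than it reduces the hydrogen-bonded aryl aldehydes, and the depside ester is inert under these neutral conditions.

**Compound list**

1 | orsellinic acid (2,4-dihydroxy-6-methylbenzoic acid) | Cc1cc(O)cc(O)c1C(=O)O | starting material
2 | benzyl 2,4-dihydroxy-6-methylbenzoate | Cc1cc(O)cc(O)c1C(=O)OCc1ccccc1 | intermediate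
3 | benzyl 3-[chloro(methoxy)methyl]-2,4-dihydroxy-6-methylbenzoate | COC(Cl)c1c(O)cc(C)c(C(=O)OCc2ccccc2)c1O | intermediate (not isolated)
4 | benzyl 3-formyl-2,4-dihydroxy-6-methylbenzoate | Cc1cc(O)c(C=O)c(O)c1C(=O)OCc1ccccc1 | intermediate
5 | benzyl 3-formyl-2,4-dihydroxy-5-iodo-6-methylbenzoate | Cc1c(I)c(O)c(C=O)c(O)c1C(=O)OCc1ccccc1 | intermediate
6 | benzyl 2,4-bis(benzyloxy)-3-formyl-5-iodo-6-methylbenzoate | Cc1c(I)c(OCc2ccccc2)c(C=O)c(OCc2ccccc2)c1C(=O)OCc1ccccc1 | intermediate
7 | benzyl 2,4-bis(benzyloxy)-3-(1,3-dioxolan-2-yl)-5-iodo-6-methylbenzoate | Cc1c(I)c(OCc2ccccc2)c(C2OCCO2)c(OCc2ccccc2)c1C(=O)OCc1ccccc1 | intermediate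
8 | {2,4-bis(benzyloxy)-5-[(benzyloxy)carbonyl]-3-(1,3-dioxolan-2-yl)-6-methylphenyl}magnesium chloride | Cc1c([Mg]Cl)c(OCc2ccccc2)c(C2OCCO2)c(OCc2ccccc2)c1C(=O)OCc1ccccc1 | intermediate (not isolated)
9 | benzyl 2,4-bis(benzyloxy)-5-(dimethoxyboranyl)-3-(1,3-dioxolan-2-yl)-6-methylbenzoate | COB(OC)c1c(C)c(C(=O)OCc2ccccc2)c(OCc2ccccc2)c(C2OCCO2)c1OCc1ccccc1 | intermediate (not isolated)
10 | benzyl 2,4-bis(benzyloxy)-3-(1,3-dioxolan-2-yl)-5-hydroxy-6-methylbenzoate | Cc1c(O)c(OCc2ccccc2)c(C2OCCO2)c(OCc2ccccc2)c1C(=O)OCc1ccccc1 | intermediate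
11 | butane-2,3-dione | CC(=O)C(C)=O | starting material
12 | tert-butyl (2E)-3-methyl-4-oxopent-2-enoate | CC(=O)/C(C)=C/C(=O)OC(C)(C)C | intermediate
13 | (2E)-3-methyl-4-oxopent-2-enoic acid | CC(=O)/C(C)=C/C(=O)O | intermediate
14 | (2E)-3-methyl-4-oxopent-2-enoyl chloride | CC(=O)/C(C)=C/C(=O)Cl | intermediate (not isolated)
15 | benzyl 2,4-bis(benzyloxy)-3-(1,3-dioxolan-2-yl)-6-methyl-5-{[(2E)-3-methyl-4-oxopent-2-enoyl]oxy}benzoate | CC(=O)/C(C)=C/C(=O)Oc1c(C)c(C(=O)OCc2ccccc2)c(OCc2ccccc2)c(C2OCCO2)c1OCc1ccccc1 | intermediate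
16 | benzyl 2,4-bis(benzyloxy)-3-(1,3-dioxolan-2-yl)-6-methyl-5-{[(2E)-7,7,7-trifluoro-3-methyl-4,6-dioxohept-2-enoyl]oxy}benzoate | O=C(CC(=O)/C(C)=C/C(=O)Oc1c(C)c(C(=O)OCc2ccccc2)c(OCc2ccccc2)c(C2OCCO2)c1OCc1ccccc1)C(F)(F)F | intermediate (not isolated)
17 | benzyl 2,4-bis(benzyloxy)-5-{[(2E)-5-diazo-3-methyl-4-oxopent-2-enoyl]oxy}-3-(1,3-dioxolan-2-yl)-6-methylbenzoate | [N-]=[N+]=CC(=O)/C(C)=C/C(=O)Oc1c(C)c(C(=O)OCc2ccccc2)c(OCc2ccccc2)c(C2OCCO2)c1OCc1ccccc1 | intermediate (key-step precursor)
18 | chloroacetaldehyde dimethyl acetal | COC(CCl)OC | starting material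
19 | lithium methoxyacetylide | [Li]C#COC | intermediate (not isolated)
20 | 3-methoxyprop-2-yn-1-ol | COC#CCO | intermediate
21 | tert-butyl[(3-methoxyprop-2-yn-1-yl)oxy]dimethylsilane | COC#CCO[Si](C)(C)C(C)(C)C | intermediate (key-step precursor)
22 | benzyl 2,4-bis(benzyloxy)-3-(1,3-dioxolan-2-yl)-6-methyl-5-{[(2E)-3-methyl-5-oxopenta-2,4-dienoyl]oxy}benzoate (vinylketene) | O=C=C/C(C)=C/C(=O)Oc1c(C)c(C(=O)OCc2ccccc2)c(OCc2ccccc2)c(C2OCCO2)c1OCc1ccccc1 | intermediate (not isolated)
23 | benzyl 2,4-bis(benzyloxy)-5-({(2E)-3-[3-({[tert-butyl(dimethyl)silyl]oxy}methyl)-2-methoxy-4-oxocyclobut-2-en-1-yl]but-2-enoyl}oxy)-3-(1,3-dioxolan-2-yl)-6-methylbenzoate (racemic at the ring CH) | COC1=C(CO[Si](C)(C)C(C)(C)C)C(=O)C1/C(C)=C/C(=O)Oc1c(C)c(C(=O)OCc2ccccc2)c(OCc2ccccc2)c(C2OCCO2)c1OCc1ccccc1 | intermediate (not isolated)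
24 | benzyl 2,4-bis(benzyloxy)-5-{[(2E,4E)-6-({[tert-butyl(dimethyl)silyl]oxy}methyl)-5-methoxy-3-methyl-7-oxohepta-2,4,6-trienoyl]oxy}-3-(1,3-dioxolan-2-yl)-6-methylbenzoate (dienylketene) | O=C=C(CO[Si](C)(C)C(C)(C)C)/C(OC)=C\C(C)=C\C(=O)Oc1c(C)c(C(=O)OCc2ccccc2)c(OCc2ccccc2)c(C2OCCO2)c1OCc1ccccc1 | intermediate (not isolated)
25 | 2,4-bis(benzyloxy)-5-[(benzyloxy)carbonyl]-3-(1,3-dioxolan-2-yl)-6-methylphenyl 3-({[tert-butyl(dimethyl)silyl]oxy}methyl)-4-methoxy-6-methyl-2-oxocyclohexa-3,5-diene-1-carboxylate (racemic at C1) | COC1=C(CO[Si](C)(C)C(C)(C)C)C(=O)C(C(=O)Oc2c(C)c(C(=O)OCc3ccccc3)c(OCc3ccccc3)c(C3OCCO3)c2OCc2ccccc2)C(C)=C1 | intermediate (not isolated)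
26 | benzyl 2,4-bis(benzyloxy)-5-{[3-({[tert-butyl(dimethyl)silyl]oxy}methyl)-2-hydroxy-4-methoxy-6-methylbenzoyl]oxy}-3-(1,3-dioxolan-2-yl)-6-methylbenzoate | COc1cc(C)c(C(=O)Oc2c(C)c(C(=O)OCc3ccccc3)c(OCc3ccccc3)c(C3OCCO3)c2OCc2ccccc2)c(O)c1CO[Si](C)(C)C(C)(C)C | intermediate (key-step product)
27 | benzyl 2,4-bis(benzyloxy)-3-formyl-5-{[2-hydroxy-3-(hydroxymethyl)-4-methoxy-6-methylbenzoyl]oxy}-6-methylbenzoate | COc1cc(C)c(C(=O)Oc2c(C)c(C(=O)OCc3ccccc3)c(OCc3ccccc3)c(C=O)c2OCc2ccccc2)c(O)c1CO | intermediate
28 | benzyl 2,4-bis(benzyloxy)-3-formyl-5-[(3-formyl-2-hydroxy-4-methoxy-6-methylbenzoyl)oxy]-6-methylbenzoate | COc1cc(C)c(C(=O)Oc2c(C)c(C(=O)OCc3ccccc3)c(OCc3ccccc3)c(C=O)c2OCc2ccccc2)c(O)c1C=O | intermediate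
29 | 3-formyl-5-[(3-formyl-2-hydroxy-4-methoxy-6-methylbenzoyl)oxy]-2,4-dihydroxy-6-methylbenzoic acid | COc1cc(C)c(C(=O)Oc2c(C)c(C(=O)O)c(O)c(C=O)c2O)c(O)c1C=O | target

**Step count**

Total: 16 steps. Longest linear sequence: 12 steps (steps 1 to 6, 9, 10, 13, 14, 15, 16, from orsellinic acid).

**Steps most likely to fail**

Step 13 (benzannulation). The E alkene may isomerise under irradiation, after which the Z vinylketene would close through the ester carbonyl oxygen. The ketene may also be lost to dimerisation or to acylation of the product phenol, and the cyclobutenone may not open cleanly on heating. The fallback gives up the ring construction and makes the depside bond by classical esterification with a preformed ring A acid. It sets out from 4 and 10. Selective O-methylation of the more acidic, less shielded 4-OH of 4 (MeI, K2CO3, acetone) should give benzyl 3-formyl-2-hydroxy-4-methoxy-6-methylbenzoate F1. Brief hydrogenolysis (H2, Pd/C, EtOAc) should give 3-formyl-2-hydroxy-4-methoxy-6-methylbenzoic acid F2. Trifluoroacetic anhydride in toluene should turn F2 into the mixed anhydride 3-formyl-2-hydroxy-4-methoxy-6-methylbenzoic trifluoroacetic anhydride F3, which acylates phenol 10 to give benzyl 2,4-bis(benzyloxy)-3-(1,3-dioxolan-2-yl)-5-[(3-formyl-2-hydroxy-4-methoxy-6-methylbenzoyl)oxy]-6-methylbenzoate F4. Hydrolysis of the acetal of F4 (1 M HCl, THF) comes back to the route at 28.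

Step 10 (diazo transfer). The lithium enolate or the amide base may attack the activated aryl ester or add in conjugate fashion to the 4-oxo-enoate before C-trifluoroacetylation, so that the substrate is consumed. The fallback installs the diazo group before the aryl ester is made. It sets out from 11 and rejoins with 10. Wittig reaction of 11 with 2-(trimethylsilyl)ethyl (triphenylphosphoranylidene)acetate should give 2-(trimethylsilyl)ethyl (2E)-3-methyl-4-oxopent-2-enoate F5. Diazo transfer on this cheap alkyl ester, a poor acyl donor, should go through 2-(trimethylsilyl)ethyl (2E)-7,7,7-trifluoro-3-methyl-4,6-dioxohept-2-enoate F6 to 2-(trimethylsilyl)ethyl (2E)-5-diazo-3-methyl-4-oxopent-2-enoate F7. Bu4NF in THF at 0 °C with buffered work-up removes the silylethyl group without acid and should give (2E)-5-diazo-3-methyl-4-oxopent-2-enoic acid F8. Carbodiimide esterification of F8 with phenol 10 (EDC·HCl, DMAP, CH2Cl2, 0 °C) comes back to the route at 17.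

Step 16 (hydrogenolysis). Reduction of one or both aryl aldehydes to the benzylic alcohol or the methyl group may compete with removal of the three benzyl groups. The fallback replaces hydrogenation by Lewis acid debenzylation. It sets out from 28: BCl3 with pentamethylbenzene as benzyl cation scavenger in CH2Cl2 at −78 °C, kept short and cold so that the ring A methyl ether next to the aldehyde is not cleaved, should give 29 directly.

**Further compounds**

F1 | step 13 | benzyl 3-formyl-2-hydroxy-4-methoxy-6-methylbenzoate | COc1cc(C)c(C(=O)OCc2ccccc2)c(O)c1C=O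
F2 | step 13 | 3-formyl-2-hydroxy-4-methoxy-6-methylbenzoic acid | COc1cc(C)c(C(=O)O)c(O)c1C=O
F3 | step 13 | 3-formyl-2-hydroxy-4-methoxy-6-methylbenzoic trifluoroacetic anhydride | COc1cc(C)c(C(=O)OC(=O)C(F)(F)F)c(O)c1C=O
F4 | step 13 | benzyl 2,4-bis(benzyloxy)-3-(1,3-dioxolan-2-yl)-5-[(3-formyl-2-hydroxy-4-methoxy-6-methylbenzoyl)oxy]-6-methylbenzoate | COc1cc(C)c(C(=O)Oc2c(C)c(C(=O)OCc3ccccc3)c(OCc3ccccc3)c(C3OCCO3)c2OCc2ccccc2)c(O)c1C=O
F5 | step 10 | 2-(trimethylsilyl)ethyl (2E)-3-methyl-4-oxopent-2-enoate | CC(=O)/C(C)=C/C(=O)OCC[Si](C)(C)C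
F6 | step 10 | 2-(trimethylsilyl)ethyl (2E)-7,7,7-trifluoro-3-methyl-4,6-dioxohept-2-enoate | O=C(CC(=O)/C(C)=C/C(=O)OCC[Si](C)(C)C)C(F)(F)F
F7 | step 10 | 2-(trimethylsilyl)ethyl (2E)-5-diazo-3-methyl-4-oxopent-2-enoate | [N-]=[N+]=CC(=O)/C(C)=C/C(=O)OCC[Si](C)(C)C
F8 | step 10 | (2E)-5-diazo-3-methyl-4-oxopent-2-enoic acid | [N-]=[N+]=CC(=O)/C(C)=C/C(=O)O
F0 | step 16 | none | none
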